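**Retrosynthetic overview**

1. Target 17 ⇐ 16 by one global hydrogenolysis (eight benzyl ethers and a C8 bromine on the catechin unit) ⇐ 15 by acetate methanolysis.
2. Key disconnection: the pyran ring C of the upper unit is opened across O1–C2 and C3–C4 as an oxa-[4+2] cycloaddition between o-quinone methide 14 (O1=C8a–C4a=C4, with catechin C6 on C4) and (E)-β-acetoxystyrene 13 (C2, C3 and ring B).
3. Enabling feature: C4 is doubly benzylic (ring A and the trioxygenated ring D) and sits ortho to the phenolic O1 on ring A, so O1–C8a–C4a–C4 is a latent 1-oxadiene; C2–C3 maps onto an E-styrene polarised by the para-oxygen of ring B.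
4. Benzhydrol 9 ⇐ C6 Grignard of 8-bromo-6-iodo-penta-O-benzylcatechin 5 + aldehyde 6; 5 ⇐ (+)-catechin 1 (C8 bromine as a blocking group); 13 ⇐ aldehyde 10 via alkenylboron chemistry.
5. Ring order: rings D/F/E are bought as (+)-catechin, rings A and B are bought as arenes, and pyran ring C is the only ring made and is closed last.

Key step: step 9

Assumption: upper-unit rings are called A (resorcinol), C (pyran) and B (catechol), catechin-unit rings D, F and E; the phosphoric acid meant is the enantiomer that delivers the (2R,3S,4S) adduct, and the remote catechin stereocentres are not expected to override catalyst control.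

**Route**

Step 1
Reactants: 1 (+)-catechin
Product: 2 (2R,3S)-5,7-bis(benzyloxy)-2-[3,4-bis(benzyloxy)phenyl]chroman-3-ol
Conditions: BnBr (4.4 equiv), K2CO3, DMF, 0 °C → rt
Reagents that add atoms: benzyl bromide, BrCc1ccccc1
Why: Williamson etherification with a carbonate base should alkylate only the four phenols and leave the secondary C3 alcohol and both stereocentres untouched.

Step 2
Reactants: 2 (2R,3S)-5,7-bis(benzyloxy)-2-[3,4-bis(benzyloxy)phenyl]chroman-3-ol
Product: 3 (2R,3S)-3,5,7-tris(benzyloxy)-2-[3,4-bis(benzyloxy)phenyl]chromane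
Conditions: NaH, BnBr, TBAI (cat.), DMF, 0 °C → rt
Reagents that add atoms: benzyl bromide, BrCc1ccccc1
Why: Williamson etherification of the remaining alcohol removes the only acidic OH before the Grignard and o-quinone methide steps, and the group leaves in the final hydrogenolysis.

Step 3
Reactants: 3 (2R,3S)-3,5,7-tris(benzyloxy)-2-[3,4-bis(benzyloxy)phenyl]chromane
Product: 4 (2R,3S)-3,5,7-tris(benzyloxy)-2-[3,4-bis(benzyloxy)phenyl]-8-bromochromane
Conditions: NBS (1.0 equiv), CH2Cl2, −20 °C → rt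
Reagents that add atoms: N-bromosuccinimide, O=C1CCC(=O)N1Br
Why: electrophilic aromatic bromination should go to C8, the most nucleophilic position of 5,7-di-O-alkylflavans, so the bromine blocks C8 and is removed in step 11.

Step 4
Reactants: 4 (2R,3S)-3,5,7-tris(benzyloxy)-2-[3,4-bis(benzyloxy)phenyl]-8-bromochromane
Product: 5 (2R,3S)-3,5,7-tris(benzyloxy)-2-[3,4-bis(benzyloxy)phenyl]-8-bromo-6-iodochromane
Conditions: NIS (1.2 equiv), TFA (10 mol %), CH2Cl2/MeCN, 0 °C → rt, dark
Reagents that add atoms: N-iodosuccinimide, O=C1CCC(=O)N1I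
Why: second electrophilic halogenation, C6 being the only free position of the trioxygenated ring D, which is far more activated than the dialkoxy ring E.

Step 5
Reactants: 5 (2R,3S)-3,5,7-tris(benzyloxy)-2-[3,4-bis(benzyloxy)phenyl]-8-bromo-6-iodochromane, 6 4-(benzyloxy)-2-hydroxybenzaldehyde
Product: 9 [4-(benzyloxy)-2-hydroxyphenyl][(2R,3S)-3,5,7-tris(benzyloxy)-2-[3,4-bis(benzyloxy)phenyl]-8-bromochroman-6-yl]methanol (both carbinol epimers), via arylmagnesium chloride 7 (not isolated), via sodium phenoxide 8 (not isolated)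
Conditions: 5, iPrMgCl·LiCl (1.1 equiv), THF, −20 → 0 °C; then 8 (from 6, NaH 1.0 equiv, THF, 0 °C), −20 °C → rt; aq NH4Cl; product used without delay (Et3N-deactivated silica)
Reagents that add atoms: none
Why: iodine–magnesium exchange is much faster at C–I than at C–Br, and 1,2-addition of the C6 Grignard to the aldehyde of the preformed phenoxide (so no Grignard is lost to the phenol) should give the 2-hydroxybenzhydrol, whose unselectively formed carbinol centre is erased in step 9.

Step 6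
Reactants: 10 3,4-bis(benzyloxy)benzaldehyde
Product: 11 2-[(E)-2-[3,4-bis(benzyloxy)phenyl]ethenyl]-4,4,5,5-tetramethyl-1,3,2-dioxaborolane
Conditions: CH2(Bpin)2, LiTMP, THF, 0 °C; then 10, −78 °C → rt
Reagents that add atoms: bis[(pinacolato)boryl]methane, CC1(C)OB(CB2OC(C)(C)C(C)(C)O2)OC1(C)C
Why: boron–Wittig olefination, in which the α-boryl carbanion adds to the aldehyde and boron–oxygen syn-elimination should give the trans alkenylboronate.

Step 7
Reactants: 11 2-[(E)-2-[3,4-bis(benzyloxy)phenyl]ethenyl]-4,4,5,5-tetramethyl-1,3,2-dioxaborolane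
Product: 12 potassium (E)-{2-[3,4-bis(benzyloxy)phenyl]ethenyl}trifluoroborate
Conditions: KHF2 (aq), MeOH, rt
Reagents that add atoms: potassium hydrogen difluoride, F.[F-].[K+]
Why: fluoride exchange at boron gives the crystalline trifluoroborate needed for copper-catalysed C–O coupling, with the alkene geometry untouched.

Step 8
Reactants: 12 potassium (E)-{2-[3,4-bis(benzyloxy)phenyl]ethenyl}trifluoroborate
Product: 13 (E)-2-[3,4-bis(benzyloxy)phenyl]ethenyl acetate
Conditions: AcOH, CuBr (10 mol %), DMAP (20 mol %), 4 Å MS, O2 (1 atm), MeCN, 40 °C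
Reagents that add atoms: acetic acid, CC(O)=O
Why: Chan–Lam-type oxidative copper-catalysed coupling of an alkenyltrifluoroborate with a carboxylic acid forms the C(sp2)–O bond with retention of geometry, so the enol acetate should be obtained as the E isomer only.

Step 9
Reactants: 9 [4-(benzyloxy)-2-hydroxyphenyl][(2R,3S)-3,5,7-tris(benzyloxy)-2-[3,4-bis(benzyloxy)phenyl]-8-bromochroman-6-yl]methanol, 13 (E)-2-[3,4-bis(benzyloxy)phenyl]ethenyl acetate
Product: 15 (2R,3S,4S)-7-(benzyloxy)-2-[3,4-bis(benzyloxy)phenyl]-4-[(2R,3S)-3,5,7-tris(benzyloxy)-2-[3,4-bis(benzyloxy)phenyl]-8-bromochroman-6-yl]chroman-3-yl acetate, via o-quinone methide 14 (not isolated)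
Conditions: TRIP (10 mol %, the enantiomer that gives 15), 13 (3 equiv), 5 Å MS, CH2Cl2, −20 °C → rt, slow addition of 9
Reagents that add atoms: none
Why: Proposed new method: the chiral phosphoric acid should dehydrate 9 to the hydrogen-bonded o-quinone methide 14 (O1=C8a–C4a=C4, stabilised by the 7-benzyloxy group and by ring D on C4), which undergoes an asynchronous inverse-electron-demand oxa-[4+2] cycloaddition with 13 in which the acetoxy-bearing carbon (future C3) bonds to C4 and the developing 4-alkoxybenzylic cation at C2 is captured by O1. The closest known reaction types are the chiral Brønsted acid-catalysed hetero-Diels–Alder reaction of o-quinone methides generated in situ from 2-hydroxybenzhydrols with electron-rich styrenes, enol ethers and enecarbamates, and the cycloaddition of o-quinone methides with anethole-type styrenes to 2,4-cis-flavans; the β-acyloxystyrene dienophile and catalyst-controlled face selection on a chiral, hindered benzhydrol are the untested elements. Ring C closes as an intermolecular [4+2] annulation, C3–C4 and O1–C2 forming in one operation and the C–O bond completing the six-membered ring by collapse of the phenol oxygen on the benzylic cation. The 2,3-trans relation should follow from the E geometry of 13 in a suprafacial addition (acetoxonium-assisted or thermodynamic closure would give the same result); the 2,4-cis and hence 3,4-trans relation should follow from the endo orientation of ring B under the E-configured 14, with the acetoxy group exo and away from ring D; the absolute (2R,3S,4S) sense should come from the catalyst pocket leaving one face of bound 14 open. The step needs head-to-tail regioselectivity, secured because the 4-benzyloxyphenyl group stabilises positive charge at C2 far better than an acetoxy group would at C3, and cross-cycloaddition over self-reaction of 14, secured by excess 13 and slow generation of 14.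

Step 10
Reactants: 15 (2R,3S,4S)-7-(benzyloxy)-2-[3,4-bis(benzyloxy)phenyl]-4-[(2R,3S)-3,5,7-tris(benzyloxy)-2-[3,4-bis(benzyloxy)phenyl]-8-bromochroman-6-yl]chroman-3-yl acetate
Product: 16 (2R,3S,4S)-7-(benzyloxy)-2-[3,4-bis(benzyloxy)phenyl]-4-[(2R,3S)-3,5,7-tris(benzyloxy)-2-[3,4-bis(benzyloxy)phenyl]-8-bromochroman-6-yl]chroman-3-ol
Conditions: K2CO3 (0.2 equiv), MeOH/THF, rt
Reagents that add atoms: none
Why: base-catalysed transesterification should remove the secondary acetate without touching benzyl ethers, the aryl bromide or any stereocentre.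

Step 11
Reactants: 16 (2R,3S,4S)-7-(benzyloxy)-2-[3,4-bis(benzyloxy)phenyl]-4-[(2R,3S)-3,5,7-tris(benzyloxy)-2-[3,4-bis(benzyloxy)phenyl]-8-bromochroman-6-yl]chroman-3-ol
Product: 17 CNP0141631.1, fisetinidol-(4α→6)-catechin, (2R,3S,4S)-2-(3,4-dihydroxyphenyl)-4-[(2R,3S)-2-(3,4-dihydroxyphenyl)-3,5,7-trihydroxychroman-6-yl]chromane-3,7-diol
Conditions: H2 (1 atm), 20% Pd(OH)2/C, Et3N (1.2 equiv), THF/MeOH/H2O, rt; filtration, Sephadex LH-20
Reagents that add atoms: none
Why: palladium-catalysed hydrogenolysis should cleave all eight benzyl ethers and the aryl C–Br bond in one operation, the amine taking up HBr so that the acid-labile C4–C6 interflavan bond is not exposed to acid, while the flavan C2–O1 bonds survive as in catechin debenzylations.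

**Compound list**

1 | (+)-catechin, (2R,3S)-2-(3,4-dihydroxyphenyl)chromane-3,5,7-triol | Oc1cc(O)c2C[C@H](O)[C@@H](c3ccc(O)c(O)c3)Oc2c1 | starting material
2 | (2R,3S)-5,7-bis(benzyloxy)-2-[3,4-bis(benzyloxy)phenyl]chroman-3-ol | O(Cc3ccccc3)c1cc(OCc3ccccc3)c2C[C@H](O)[C@@H](c4ccc(OCc3ccccc3)c(OCc3ccccc3)c4)Oc2c1 | intermediate
3 | (2R,3S)-3,5,7-tris(benzyloxy)-2-[3,4-bis(benzyloxy)phenyl]chromane | O(Cc3ccccc3)c1cc(OCc3ccccc3)c2C[C@H](OCc3ccccc3)[C@@H](c4ccc(OCc3ccccc3)c(OCc3ccccc3)c4)Oc2c1 | intermediate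
4 | (2R,3S)-3,5,7-tris(benzyloxy)-2-[3,4-bis(benzyloxy)phenyl]-8-bromochromane | O(Cc3ccccc3)c1cc(OCc3ccccc3)c2C[C@H](OCc3ccccc3)[C@@H](c4ccc(OCc3ccccc3)c(OCc3ccccc3)c4)Oc2c1Br | intermediate
5 | (2R,3S)-3,5,7-tris(benzyloxy)-2-[3,4-bis(benzyloxy)phenyl]-8-bromo-6-iodochromane | O(Cc3ccccc3)c1c(I)c(OCc3ccccc3)c2C[C@H](OCc3ccccc3)[C@@H](c4ccc(OCc3ccccc3)c(OCc3ccccc3)c4)Oc2c1Br | intermediate
6 | 4-(benzyloxy)-2-hydroxybenzaldehyde | O=Cc1ccc(OCc2ccccc2)cc1O | starting material
7 | [(2R,3S)-3,5,7-tris(benzyloxy)-2-[3,4-bis(benzyloxy)phenyl]-8-bromochroman-6-yl]magnesium chloride (LiCl complex) | O(Cc3ccccc3)c1c([Mg]Cl)c(OCc3ccccc3)c2C[C@H](OCc3ccccc3)[C@@H](c4ccc(OCc3ccccc3)c(OCc3ccccc3)c4)Oc2c1Br | intermediate (not isolated)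
8 | sodium 5-(benzyloxy)-2-formylphenoxide | [Na+].[O-]c1cc(OCc2ccccc2)ccc1C=O | intermediate (not isolated)
9 | [4-(benzyloxy)-2-hydroxyphenyl][(2R,3S)-3,5,7-tris(benzyloxy)-2-[3,4-bis(benzyloxy)phenyl]-8-bromochroman-6-yl]methanol, carbinol epimers | O(Cc3ccccc3)c1c(C(O)c5ccc(OCc3ccccc3)cc5O)c(OCc3ccccc3)c2C[C@H](OCc3ccccc3)[C@@H](c4ccc(OCc3ccccc3)c(OCc3ccccc3)c4)Oc2c1Br | intermediate
10 | 3,4-bis(benzyloxy)benzaldehyde | O=Cc1ccc(OCc2ccccc2)c(OCc2ccccc2)c1 | starting material
11 | 2-[(E)-2-[3,4-bis(benzyloxy)phenyl]ethenyl]-4,4,5,5-tetramethyl-1,3,2-dioxaborolane | CC1(C)OB(/C=C/c2ccc(OCc3ccccc3)c(OCc3ccccc3)c2)OC1(C)C | intermediate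
12 | potassium (E)-{2-[3,4-bis(benzyloxy)phenyl]ethenyl}trifluoroborate | [K+].F[B-](F)(F)/C=C/c1ccc(OCc2ccccc2)c(OCc2ccccc2)c1 | intermediate
13 | (E)-2-[3,4-bis(benzyloxy)phenyl]ethenyl acetate | CC(=O)O/C=C/c1ccc(OCc2ccccc2)c(OCc2ccccc2)c1 | intermediate
14 | 3-(benzyloxy)-6-{[(2R,3S)-3,5,7-tris(benzyloxy)-2-[3,4-bis(benzyloxy)phenyl]-8-bromochroman-6-yl]methylidene}cyclohexa-2,4-dien-1-one | O(Cc3ccccc3)c1c(C=C5C=CC(OCc3ccccc3)=CC5=O)c(OCc3ccccc3)c2C[C@H](OCc3ccccc3)[C@@H](c4ccc(OCc3ccccc3)c(OCc3ccccc3)c4)Oc2c1Br | intermediate (not isolated)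
15 | (2R,3S,4S)-7-(benzyloxy)-2-[3,4-bis(benzyloxy)phenyl]-4-[(2R,3S)-3,5,7-tris(benzyloxy)-2-[3,4-bis(benzyloxy)phenyl]-8-bromochroman-6-yl]chroman-3-yl acetate | O(Cc3ccccc3)c1ccc2c(c1)O[C@H](c4ccc(OCc3ccccc3)c(OCc3ccccc3)c4)[C@@H](OC(C)=O)[C@@H]2c1c(OCc3ccccc3)c(Br)c2c(c1OCc3ccccc3)C[C@H](OCc3ccccc3)[C@@H](c4ccc(OCc3ccccc3)c(OCc3ccccc3)c4)O2 | intermediate
16 | (2R,3S,4S)-7-(benzyloxy)-2-[3,4-bis(benzyloxy)phenyl]-4-[(2R,3S)-3,5,7-tris(benzyloxy)-2-[3,4-bis(benzyloxy)phenyl]-8-bromochroman-6-yl]chroman-3-ol | O(Cc3ccccc3)c1ccc2c(c1)O[C@H](c4ccc(OCc3ccccc3)c(OCc3ccccc3)c4)[C@@H](O)[C@@H]2c1c(OCc3ccccc3)c(Br)c2c(c1OCc3ccccc3)C[C@H](OCc3ccccc3)[C@@H](c4ccc(OCc3ccccc3)c(OCc3ccccc3)c4)O2 | intermediate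
17 | CNP0141631.1, fisetinidol-(4α→6)-catechin | Oc1ccc2c(c1)O[C@H](c1ccc(O)c(O)c1)[C@@H](O)[C@@H]2c1c(O)cc2c(c1O)C[C@H](O)[C@@H](c1ccc(O)c(O)c1)O2 | target

**Summary**

Total step count: 11. Longest linear sequence: 8 steps (steps 1–5, 9, 10, 11).

Steps most likely to fail:

1. Step 9 (Proposed new method). The catalyst may not discriminate the two faces of the hindered o-quinone methide well enough, exo approach may compete, or 14 may oligomerise if the cycloaddition is slow. The fallback uses known reaction types, sets out from 9 and 12 and returns at 16.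
   - Hydrolysis of 12 (TMSCl, H2O, MeCN) should give (E)-2-[3,4-bis(benzyloxy)phenyl]ethenylboronic acid F1.
   - Chiral biphenol-catalysed asymmetric conjugate alkenylation of the o-quinone methide generated from 9 with F1 (3,3′-dibromo-BINOL catalyst, 4 Å MS, toluene) should set C4 and give the 1,1,3-triarylpropene 5-(benzyloxy)-2-[(1S,2E)-3-[3,4-bis(benzyloxy)phenyl]-1-[(2R,3S)-3,5,7-tris(benzyloxy)-2-[3,4-bis(benzyloxy)phenyl]-8-bromochroman-6-yl]prop-2-en-1-yl]phenol F2.
   - Shi asymmetric epoxidation of the E-alkene (fructose-derived ketone of the enantiomeric series that gives the (S,S)-oxirane, Oxone, buffered MeCN/DMM/H2O, 0 °C) should give the trans-epoxide 5-(benzyloxy)-2-{(S)-[(2S,3S)-3-[3,4-bis(benzyloxy)phenyl]oxiran-2-yl][(2R,3S)-3,5,7-tris(benzyloxy)-2-[3,4-bis(benzyloxy)phenyl]-8-bromochroman-6-yl]methyl}phenol F3.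
   - CSA-catalysed 6-endo opening of the oxirane at the 4-alkoxybenzylic carbon by the phenol, with inversion, closes the same pyran ring as the last ring and should give 16.

2. Step 5. Addition of the doubly ortho-substituted aryl Grignard to the deactivated phenoxide-aldehyde may be slow, so that protonation back to 4 or halogen scrambling competes, and the electron-rich benzhydrol may ionise during isolation. The fallback reverses the polarity, sets out from 4 and returns at 9. Vilsmeier–Haack formylation of 4 (POCl3, DMF, 0 → 60 °C; aq NaOAc) at the only free position C6 should give (2R,3S)-3,5,7-tris(benzyloxy)-2-[3,4-bis(benzyloxy)phenyl]-8-bromochromane-6-carbaldehyde F4. Commercial 3-(benzyloxy)phenol (Oc1cccc(OCc2ccccc2)c1) is converted with EtMgBr into bromomagnesium 3-(benzyloxy)phenoxide F5, whose chelation-controlled ortho-selective hydroxyalkylation with F4 (toluene/CH2Cl2, rt), para to the benzyloxy group, should give 9.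

3. Step 8. Protodeboronation or oxidative homocoupling of the electron-rich alkenylborate, or erosion of alkene geometry, may lower the supply of pure E-13. The fallback sets out from 11 and returns at 13. Oxidation of the alkenylboronate (H2O2, pH 7 phosphate buffer, THF, 0 °C) should give [3,4-bis(benzyloxy)phenyl]acetaldehyde F6. Enol acetylation under equilibrating conditions (Ac2O, KOAc, 120 °C) should give 13 as the major E isomer, to be separated from the Z isomer by crystallisation or chromatography.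

Further compounds
F1 | step 9 | (E)-2-[3,4-bis(benzyloxy)phenyl]ethenylboronic acid | OB(O)/C=C/c1ccc(OCc2ccccc2)c(OCc2ccccc2)c1
F2 | step 9 | 5-(benzyloxy)-2-[(1S,2E)-3-[3,4-bis(benzyloxy)phenyl]-1-[(2R,3S)-3,5,7-tris(benzyloxy)-2-[3,4-bis(benzyloxy)phenyl]-8-bromochroman-6-yl]prop-2-en-1-yl]phenol | O(Cc3ccccc3)c1ccc(c(O)c1)[C@H](/C=C/c4ccc(OCc3ccccc3)c(OCc3ccccc3)c4)c1c(OCc3ccccc3)c(Br)c2c(c1OCc3ccccc3)C[C@H](OCc3ccccc3)[C@@H](c4ccc(OCc3ccccc3)c(OCc3ccccc3)c4)O2
F3 | step 9 | 5-(benzyloxy)-2-{(S)-[(2S,3S)-3-[3,4-bis(benzyloxy)phenyl]oxiran-2-yl][(2R,3S)-3,5,7-tris(benzyloxy)-2-[3,4-bis(benzyloxy)phenyl]-8-bromochroman-6-yl]methyl}phenol | O(Cc3ccccc3)c1ccc(c(O)c1)[C@H]([C@@H]5O[C@H]5c4ccc(OCc3ccccc3)c(OCc3ccccc3)c4)c1c(OCc3ccccc3)c(Br)c2c(c1OCc3ccccc3)C[C@H](OCc3ccccc3)[C@@H](c4ccc(OCc3ccccc3)c(OCc3ccccc3)c4)O2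
F4 | step 5 | (2R,3S)-3,5,7-tris(benzyloxy)-2-[3,4-bis(benzyloxy)phenyl]-8-bromochromane-6-carbaldehyde | O(Cc3ccccc3)c1c(C=O)c(OCc3ccccc3)c2C[C@H](OCc3ccccc3)[C@@H](c4ccc(OCc3ccccc3)c(OCc3ccccc3)c4)Oc2c1Br
F5 | step 5 | bromomagnesium 3-(benzyloxy)phenoxide | Br[Mg]Oc1cccc(OCc2ccccc2)c1
F6 | step 8 | [3,4-bis(benzyloxy)phenyl]acetaldehyde | O=CCc1ccc(OCc2ccccc2)c(OCc2ccccc2)c1
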